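**Strategy.** Germacrane locants are used (lactone oxygen on C6, C11 on C7, oxygens on C8 and C9). The ten-membered ring A is cut at C9–C10: C9 is an allylic carbinol bonded to C10 of the Z C1=C10 alkene, so a Z-alkenyl iodide and a C9 aldehyde are the ring ends. One ligand-controlled Nozaki–Hiyama–Kishi addition forms C9–C10, closes ring A and sets C9, leaving it as the only free hydroxyl. The precursor is the finished trans α-methylene lactone (ring B; C6, C7, C8 set) bearing the α-silyloxy aldehyde on C7 and the E-C4=C5 chain ending in the Z-iodide, made from geranyl acetate and a glyceraldehyde-derived allylboronate.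

Key step: step 13

Remarks on the chemistry:
- Stereochemical reading used throughout: 6R,7S,8R,9R, epoxy ester 2S,3S; ring B is trans-fused (H6 and H7 anti); the C8 and C9 oxygens are syn.
- C8 is carried as a triethylsilyl ether, not an arylmethyl ether. It arises together with the C9 aldehyde from a 1,2-diol in two operations and comes off without an oxidant.
- Assumption: geranyl acetate and (S)-glyceraldehyde acetonide are purchased. The antipode of the sulfonamide ligand that gives 9R is picked in a small screen of both.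

**Step 1**
Reactants: 1 geranyl acetate
Product: 2 (2E)-5-(3,3-dimethyloxiran-2-yl)-3-methylpent-2-en-1-yl acetate (racemic at the epoxide carbon)
Conditions: mCPBA (1.05 equiv), NaHCO3, CH2Cl2, 0 °C
Reagents that add atoms: 3-chloroperoxybenzoic acid, OOC(=O)c1cccc(Cl)c1
Why: Prilezhaev epoxidation should take the electron-rich terminal trisubstituted alkene and leave the allylic one, which the acetate deactivates; the racemic centre is cut out in step 2.

**Step 2**
Reactants: 2 (2E)-5-(3,3-dimethyloxiran-2-yl)-3-methylpent-2-en-1-yl acetate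
Product: 4 (2E)-3-methyl-6-oxohex-2-en-1-yl acetate, via racemic glycol 3 (not isolated)
Conditions: H5IO6 (1.2 equiv), THF/H2O, 0 °C → rt
Reagents that add atoms: none
Why: Acid-catalysed epoxide hydration followed by Malaprade glycol cleavage should release acetone and the aldehyde that becomes C1, with the E alkene and acetate untouched.

**Step 3**
Reactants: 4 (2E)-3-methyl-6-oxohex-2-en-1-yl acetate; 5 ethyltriphenylphosphonium iodide
Product: 9 (2E,6Z)-7-iodo-3-methylocta-2,6-dien-1-yl acetate, via ethylidenetriphenylphosphorane 6 (not isolated), via (1-iodoethyl)triphenylphosphonium iodide 7 (not isolated), via (1-iodoethylidene)triphenylphosphorane 8 (not isolated)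
Conditions: 5, n-BuLi, THF, rt; I2, −78 °C; NaN(SiMe3)2, −20 °C; then 4, −78 → −20 °C
Reagents that add atoms: iodine, [I][I]
Why: Wittig olefination with the α-iodo ylide (Stork–Zhao type) should give the Z-2-iodoalkene through kinetic cis-oxaphosphetane formation, and at −78 °C the ylide should take the aldehyde and spare the acetate.

**Step 4**
Reactants: 9 (2E,6Z)-7-iodo-3-methylocta-2,6-dien-1-yl acetate
Product: 10 (2E,6Z)-7-iodo-3-methylocta-2,6-dien-1-ol
Conditions: K2CO3, MeOH, 0 °C → rt
Reagents that add atoms: none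
Why: Base-catalysed transesterification (methanolysis) should free the allylic alcohol without touching the alkenyl iodide.

**Step 5**
Reactants: 10 (2E,6Z)-7-iodo-3-methylocta-2,6-dien-1-ol
Product: 11 (2E,6Z)-7-iodo-3-methylocta-2,6-dienal
Conditions: MnO2 (excess), CH2Cl2, rt
Reagents that add atoms: none
Why: Allylic alcohol oxidation with MnO2 should stop at the E-enal (the C6 aldehyde).

**Step 6**
Reactants: 12 (4S)-2,2-dimethyl-1,3-dioxolane-4-carbaldehyde
Product: 13 (4R)-4-(2,2-dibromoethenyl)-2,2-dimethyl-1,3-dioxolane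
Conditions: CBr4, PPh3, CH2Cl2, 0 °C
Reagents that add atoms: carbon tetrabromide, BrC(Br)(Br)Br
Why: Ramirez dibromo-olefination (first half of the Corey–Fuchs sequence) runs without base, so the α-alkoxy stereocentre that becomes C8 should not epimerise.

**Step 7**
Reactants: 13 (4R)-4-(2,2-dibromoethenyl)-2,2-dimethyl-1,3-dioxolane
Product: 15 methyl 3-[(4R)-2,2-dimethyl-1,3-dioxolan-4-yl]prop-2-ynoate, via lithium acetylide 14 (not isolated)
Conditions: n-BuLi (2.1 equiv), THF, −78 °C; then ClCO2Me, −78 → 0 °C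
Reagents that add atoms: methyl chloroformate, COC(=O)Cl
Why: The second half of the Corey–Fuchs reaction (Br/Li exchange, rearrangement to the acetylide) followed by C-acylation should give the ynoate with C8 untouched.

**Step 8**
Reactants: 15 methyl 3-[(4R)-2,2-dimethyl-1,3-dioxolan-4-yl]prop-2-ynoate
Product: 17 methyl (2Z)-3-[(4R)-2,2-dimethyl-1,3-dioxolan-4-yl]-2-[(4,4,5,5-tetramethyl-1,3,2-dioxaborolan-2-yl)methyl]prop-2-enoate, via α-alumino enoate 16 (not isolated)
Conditions: iBu2AlH, HMPA, THF, 0 °C; 15; then ICH2B(pin), 0 °C → rt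
Reagents that add atoms: 2-(iodomethyl)-4,4,5,5-tetramethyl-1,3,2-dioxaborolane, ICB1OC(C)(C)C(C)(C)O1
Why: Conjugate hydroalumination of the ynoate and α-alkylation of the resulting vinylalane place H and CH2B cis, so the dioxolanyl group ends cis to the ester (Z), the geometry that step 9 needs.

**Step 9**
Reactants: 11 (2E,6Z)-7-iodo-3-methylocta-2,6-dienal; 17 methyl (2Z)-3-[(4R)-2,2-dimethyl-1,3-dioxolan-4-yl]-2-[(4,4,5,5-tetramethyl-1,3,2-dioxaborolan-2-yl)methyl]prop-2-enoate
Product: 19 (4S,5R)-4-[(4R)-2,2-dimethyl-1,3-dioxolan-4-yl]-5-[(1E,5Z)-6-iodo-2-methylhepta-1,5-dien-1-yl]-3-methylideneoxolan-2-one, via open-chain borate 18 (not isolated)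
Conditions: Sc(OTf)3 (10 mol %), toluene, 0 °C → rt; then pyridinium p-toluenesulfonate (cat.), rt
Reagents that add atoms: none
Why: 2-Alkoxycarbonyl allylboration with lactonisation goes through a closed Zimmerman–Traxler chair in which the dioxolanyl group, trans to CH2B, sits equatorial, so C6–O and C7–C8 come out anti (trans lactone), while allylic strain with the cis ester holds C8–H in the alkene plane and the aldehyde approaches C7 anti to the C8–O bond (Felkin–Anh sense), which should set C7 as S and hence C6 as R from the pool-derived C8.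

**Step 10**
Reactants: 19 (4S,5R)-4-[(4R)-2,2-dimethyl-1,3-dioxolan-4-yl]-5-[(1E,5Z)-6-iodo-2-methylhepta-1,5-dien-1-yl]-3-methylideneoxolan-2-one
Product: 20 (4R,5R)-4-[(1R)-1,2-dihydroxyethyl]-5-[(1E,5Z)-6-iodo-2-methylhepta-1,5-dien-1-yl]-3-methylideneoxolan-2-one
Conditions: AcOH/H2O (4:1), 40 °C
Reagents that add atoms: none
Why: Mild acetal hydrolysis should free the C8/C9 diol without opening the lactone or ionising the allylic C6–O bond; no centre changes (the C7 descriptor changes by the priority rule only).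

**Step 11**
Reactants: 20 (4R,5R)-4-[(1R)-1,2-dihydroxyethyl]-5-[(1E,5Z)-6-iodo-2-methylhepta-1,5-dien-1-yl]-3-methylideneoxolan-2-one
Product: 21 (4S,5R)-4-[(1R)-1,2-bis(triethylsilyloxy)ethyl]-5-[(1E,5Z)-6-iodo-2-methylhepta-1,5-dien-1-yl]-3-methylideneoxolan-2-one
Conditions: Et3SiOTf (2.5 equiv), 2,6-lutidine, CH2Cl2, −78 °C
Reagents that add atoms: triethylsilyl trifluoromethanesulfonate, CC[Si](CC)(CC)OS(=O)(=O)C(F)(F)F
Why: Silylation with the triflate is fast at −78 °C, so both hydroxyls should be capped before the free C8 hydroxyl can attack the lactone carbonyl.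

**Step 12**
Reactants: 21 (4S,5R)-4-[(1R)-1,2-bis(triethylsilyloxy)ethyl]-5-[(1E,5Z)-6-iodo-2-methylhepta-1,5-dien-1-yl]-3-methylideneoxolan-2-one
Product: 22 (2R)-2-{(2R,3S)-2-[(1E,5Z)-6-iodo-2-methylhepta-1,5-dien-1-yl]-4-methylidene-5-oxooxolan-3-yl}-2-(triethylsilyloxy)acetaldehyde
Conditions: (COCl)2, DMSO, CH2Cl2, −78 → −40 °C; Et3N, −78 → 0 °C
Reagents that add atoms: none
Why: Under Swern conditions the activated sulfoxide cleaves and oxidises a primary triethylsilyl ether directly while the hindered secondary one stays, giving the C9 aldehyde in one operation; cold amine quench guards C8 against epimerisation.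

**Step 13**
Reactants: 22 (2R)-2-{(2R,3S)-2-[(1E,5Z)-6-iodo-2-methylhepta-1,5-dien-1-yl]-4-methylidene-5-oxooxolan-3-yl}-2-(triethylsilyloxy)acetaldehyde
Product: 24 (6R,7S,8R,9R)-9-hydroxy-8-(triethylsilyloxy)germacra-1(10)Z,4E,11(13)-trien-12,6-olide, via alkenylchromium dichloride 23 (not isolated)
Conditions: CrCl2 (6 equiv), N-[2-(4-isopropyl-4,5-dihydro-1,3-oxazol-2-yl)-6-methylphenyl]methanesulfonamide (single antipode, 6.6 equiv), Et3N, NiCl2 (10 mol %), THF/MeCN, 22 added over 12 h to 2 mM, rt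
Reagents that add atoms: none
Why: Zerovalent nickel (from NiCl2 and CrCl2) inserts into the C10–I bond with retention of the Z geometry and passes the alkenyl group to trivalent chromium (23), which adds 1,2 to the C9 aldehyde. This is a Nozaki–Hiyama–Kishi macrocyclisation in its ligand-controlled asymmetric form. Ring A closes by intramolecular carbonyl addition in the 10-exo-trig mode, C10 attacking C9 with the C=O outside the new ring. C9 is set by the chiral sulfonamide on chromium, which must override the Felkin–Anh preference of the α-silyloxy aldehyde for the 9S epimer; the wanted 9R alcohol is syn to the C8 ether. The step also needs the aldehyde to react in preference to the lactone carbonyl and the exocyclic acrylate, which the non-basic, aldehyde-selective organochromium provides, and ring closure to beat oligomerisation, which the cis C1=C10 geometry, the rigid trans lactone and slow addition at high dilution favour.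

**Step 14**
Reactants: 24 (6R,7S,8R,9R)-9-hydroxy-8-(triethylsilyloxy)germacra-1(10)Z,4E,11(13)-trien-12,6-olide
Product: 25 (6R,7S,8R,9R)-9-acetoxy-8-(triethylsilyloxy)germacra-1(10)Z,4E,11(13)-trien-12,6-olide
Conditions: Ac2O, pyridine, 4-(dimethylamino)pyridine (cat.), CH2Cl2, 0 °C
Reagents that add atoms: acetic anhydride, CC(=O)OC(C)=O
Why: Nucleophile-catalysed acylation of the only free hydroxyl (C9) should proceed with retention.

**Step 15**
Reactants: 25 (6R,7S,8R,9R)-9-acetoxy-8-(triethylsilyloxy)germacra-1(10)Z,4E,11(13)-trien-12,6-olide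
Product: 26 (6R,7R,8R,9R)-9-acetoxy-8-hydroxygermacra-1(10)Z,4E,11(13)-trien-12,6-olide
Conditions: HF·pyridine, pyridine, THF, 0 °C
Reagents that add atoms: none
Why: Fluoride-mediated desilylation in buffered, weakly acidic medium should free C8–OH without acetate migration or lactone opening (C7 descriptor changes by the priority rule only).

**Step 16**
Reactants: 27 angelic acid
Product: 28 (2Z)-2-methylbut-2-en-1-ol
Conditions: LiAlH4, Et2O, 0 °C
Reagents that add atoms: none
Why: Hydride reduction of the trisubstituted α,β-unsaturated acid should give the allylic alcohol with the Z alkene intact.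

**Step 17**
Reactants: 28 (2Z)-2-methylbut-2-en-1-ol
Product: 29 [(2R,3S)-2,3-dimethyloxiran-2-yl]methanol
Conditions: Ti(OiPr)4 (10 mol %), D-(−)-diethyl tartrate (12 mol %), t-BuOOH, 4 Å molecular sieves, CH2Cl2, −20 °C
Reagents that add atoms: tert-butyl hydroperoxide, CC(C)(C)OO
Why: Sharpless asymmetric epoxidation, in which the D-(−)-tartrate–titanium complex delivers oxygen to the alkene face that gives the 2R,3S epoxy alcohol; the trans relation of the methyl groups follows from the Z alkene.

**Step 18**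
Reactants: 29 [(2R,3S)-2,3-dimethyloxiran-2-yl]methanol
Product: 30 (2S,3S)-2,3-dimethyloxirane-2-carboxylic acid
Conditions: RuCl3·xH2O (2 mol %), NaIO4, CCl4/MeCN/H2O, 0 °C → rt
Reagents that add atoms: sodium periodate, [Na+].[O-]I(=O)(=O)=O
Why: RuO4-catalysed oxidation of the primary alcohol to the acid leaves the epoxide and both centres untouched (the C2 descriptor changes by the priority rule only).

**Step 19**
Reactants: 26 (6R,7R,8R,9R)-9-acetoxy-8-hydroxygermacra-1(10)Z,4E,11(13)-trien-12,6-olide; 30 (2S,3S)-2,3-dimethyloxirane-2-carboxylic acid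
Product: 32 (6R,7S,8R,9R)-9-acetoxy-8-[(2S,3S)-2,3-dimethyloxirane-2-carbonyloxy]germacra-1(10)Z,4E,11(13)-trien-12,6-olide (CNP0304643.2), via mixed anhydride 31 (not isolated)
Conditions: 30, 2,4,6-trichlorobenzoyl chloride, Et3N, toluene, rt; then 26, 4-(dimethylamino)pyridine, 0 °C → rt
Reagents that add atoms: none
Why: Yamaguchi esterification activates the hindered α-quaternary epoxy acid as a mixed anhydride that acylates the C8 hydroxyl with retention; preforming the anhydride and keeping the temperature low limits acetyl migration from C9.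

**Compound list**

1 | geranyl acetate, (2E)-3,7-dimethylocta-2,6-dien-1-yl acetate | CC(C)=CCC/C(C)=C/COC(C)=O | starting material
2 | (2E)-5-(3,3-dimethyloxiran-2-yl)-3-methylpent-2-en-1-yl acetate (racemic) | CC1(C)OC1CC/C(C)=C/COC(C)=O | intermediate
3 | (2E)-6,7-dihydroxy-3,7-dimethyloct-2-en-1-yl acetate (racemic glycol, not isolated) | CC(C)(O)C(O)CC/C(C)=C/COC(C)=O | intermediate
4 | (2E)-3-methyl-6-oxohex-2-en-1-yl acetate | O=CCC/C(C)=C/COC(C)=O | intermediate
5 | ethyltriphenylphosphonium iodide | [I-].CC[P+](c1ccccc1)(c1ccccc1)c1ccccc1 | starting material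
6 | ethylidenetriphenylphosphorane (not isolated) | CC=P(c1ccccc1)(c1ccccc1)c1ccccc1 | intermediate
7 | (1-iodoethyl)triphenylphosphonium iodide (not isolated) | [I-].CC(I)[P+](c1ccccc1)(c1ccccc1)c1ccccc1 | intermediate
8 | (1-iodoethylidene)triphenylphosphorane (not isolated) | CC(I)=P(c1ccccc1)(c1ccccc1)c1ccccc1 | intermediate
9 | (2E,6Z)-7-iodo-3-methylocta-2,6-dien-1-yl acetate | CC(=O)OC/C=C(\C)CC/C=C(/C)I | intermediate
10 | (2E,6Z)-7-iodo-3-methylocta-2,6-dien-1-ol | OC/C=C(\C)CC/C=C(/C)I | intermediate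
11 | (2E,6Z)-7-iodo-3-methylocta-2,6-dienal | O=C/C=C(\C)CC/C=C(/C)I | intermediate
12 | (4S)-2,2-dimethyl-1,3-dioxolane-4-carbaldehyde, (S)-glyceraldehyde acetonide | O=C[C@@H]1COC(C)(C)O1 | starting material
13 | (4R)-4-(2,2-dibromoethenyl)-2,2-dimethyl-1,3-dioxolane | BrC(Br)=C[C@@H]1COC(C)(C)O1 | intermediate
14 | lithium acetylide of (4R)-4-ethynyl-2,2-dimethyl-1,3-dioxolane (not isolated) | [Li]C#C[C@@H]1COC(C)(C)O1 | intermediate
15 | methyl 3-[(4R)-2,2-dimethyl-1,3-dioxolan-4-yl]prop-2-ynoate | COC(=O)C#C[C@@H]1COC(C)(C)O1 | intermediate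
16 | methyl (2E)-2-(diisobutylalumanyl)-3-[(4R)-2,2-dimethyl-1,3-dioxolan-4-yl]prop-2-enoate (not isolated) | COC(=O)/C([Al](CC(C)C)CC(C)C)=C\[C@@H]1COC(C)(C)O1 | intermediate
17 | methyl (2Z)-3-[(4R)-2,2-dimethyl-1,3-dioxolan-4-yl]-2-[(4,4,5,5-tetramethyl-1,3,2-dioxaborolan-2-yl)methyl]prop-2-enoate | COC(=O)/C(CB1OC(C)(C)C(C)(C)O1)=C\[C@@H]2COC(C)(C)O2 | intermediate
18 | open-chain pinacol borate of the anti hydroxy ester (C6 R, C7 S, C8 R; not isolated) | COC(=O)C(=C)[C@@H]([C@H](OB2OC(C)(C)C(C)(C)O2)/C=C(\C)CC/C=C(/C)I)[C@@H]1COC(C)(C)O1 | intermediate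
19 | (4S,5R)-4-[(4R)-2,2-dimethyl-1,3-dioxolan-4-yl]-5-[(1E,5Z)-6-iodo-2-methylhepta-1,5-dien-1-yl]-3-methylideneoxolan-2-one | CC1(C)OC[C@H](O1)[C@H]2C(=C)C(=O)O[C@@H]2/C=C(\C)CC/C=C(/C)I | intermediate
20 | (4R,5R)-4-[(1R)-1,2-dihydroxyethyl]-5-[(1E,5Z)-6-iodo-2-methylhepta-1,5-dien-1-yl]-3-methylideneoxolan-2-one | OC[C@H](O)[C@H]1C(=C)C(=O)O[C@@H]1/C=C(\C)CC/C=C(/C)I | intermediate
21 | (4S,5R)-4-[(1R)-1,2-bis(triethylsilyloxy)ethyl]-5-[(1E,5Z)-6-iodo-2-methylhepta-1,5-dien-1-yl]-3-methylideneoxolan-2-one | CC[Si](CC)(CC)OC[C@H](O[Si](CC)(CC)CC)[C@H]1C(=C)C(=O)O[C@@H]1/C=C(\C)CC/C=C(/C)I | intermediate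
22 | (2R)-2-{(2R,3S)-2-[(1E,5Z)-6-iodo-2-methylhepta-1,5-dien-1-yl]-4-methylidene-5-oxooxolan-3-yl}-2-(triethylsilyloxy)acetaldehyde (key-step precursor) | O=C[C@H](O[Si](CC)(CC)CC)[C@H]1C(=C)C(=O)O[C@@H]1/C=C(\C)CC/C=C(/C)I | intermediate
23 | Z-alkenylchromium dichloride derived from 22 (not isolated) | O=C[C@H](O[Si](CC)(CC)CC)[C@H]1C(=C)C(=O)O[C@@H]1/C=C(\C)CC/C=C(/C)[Cr](Cl)Cl | intermediate
24 | (6R,7S,8R,9R)-9-hydroxy-8-(triethylsilyloxy)germacra-1(10)Z,4E,11(13)-trien-12,6-olide (key-step product) | C=C1C(=O)O[C@@H]2/C=C(\C)CC/C=C(/C)[C@@H](O)[C@H](O[Si](CC)(CC)CC)[C@@H]12 | intermediate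
25 | (6R,7S,8R,9R)-9-acetoxy-8-(triethylsilyloxy)germacra-1(10)Z,4E,11(13)-trien-12,6-olide | C=C1C(=O)O[C@@H]2/C=C(\C)CC/C=C(/C)[C@@H](OC(C)=O)[C@H](O[Si](CC)(CC)CC)[C@@H]12 | intermediate
26 | (6R,7R,8R,9R)-9-acetoxy-8-hydroxygermacra-1(10)Z,4E,11(13)-trien-12,6-olide | C=C1C(=O)O[C@@H]2/C=C(\C)CC/C=C(/C)[C@@H](OC(C)=O)[C@H](O)[C@@H]12 | intermediate
27 | angelic acid, (2Z)-2-methylbut-2-enoic acid | C/C=C(/C)C(=O)O | starting material
28 | (2Z)-2-methylbut-2-en-1-ol | C/C=C(/C)CO | intermediate
29 | [(2R,3S)-2,3-dimethyloxiran-2-yl]methanol | OC[C@@]1(C)O[C@H]1C | intermediate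
30 | (2S,3S)-2,3-dimethyloxirane-2-carboxylic acid | OC(=O)[C@@]1(C)O[C@H]1C | intermediate
31 | (2S,3S)-2,3-dimethyloxirane-2-carboxylic 2,4,6-trichlorobenzoic anhydride (not isolated) | O=C(OC(=O)c1c(Cl)cc(Cl)cc1Cl)[C@@]2(C)O[C@H]2C | intermediate
32 | (6R,7S,8R,9R)-9-acetoxy-8-[(2S,3S)-2,3-dimethyloxirane-2-carbonyloxy]germacra-1(10)Z,4E,11(13)-trien-12,6-olide | C=C1C(=O)O[C@@H]2/C=C(\C)CC/C=C(/C)[C@@H](OC(C)=O)[C@H](OC(=O)[C@@]3(C)O[C@H]3C)[C@@H]12 | target

**Step count.** Total: 19 steps. Longest linear sequence: 13 steps (1, 2, 3, 4, 5, 9, 10, 11, 12, 13, 14, 15, 19, from geranyl acetate).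

**Steps most likely to fail**

1. Step 13. Intermolecular coupling may outrun ring closure, or the aldehyde may be attacked on the Felkin face despite the ligand, so that the 9S alcohol dominates. Fallback, from 22 back to 24: close the ring without the chiral ligand (CrCl2, NiCl2 cat., DMSO/THF, high dilution) and accept the epimer mixture of 24 and the 9S alcohol F1. Oxidise the mixture with Dess–Martin periodinane to the macrocyclic C9 enone F2. Then set C9 by a Corey–Bakshi–Shibata reduction (B-methyl oxazaborolidine from diphenylprolinol, catecholborane, −40 °C; catalyst antipode chosen for hydride delivery giving 9R), which returns 24. The stereocentre is then made by ketone reduction and no longer in the C–C bond formation.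

2. Step 9. The open-chain control of the C7 face may be weak (addition syn to the C8–O bond), or the ester-deactivated allylboronate may stall with the enal. Fallback, from 17 back to 19, with alkene geometry and face fixed by a ring:
   - Oxidise the C–B bond (NaBO3·4H2O, THF/H2O) to the allylic alcohol F3.
   - Appel bromination (CBr4, PPh3) gives the allylic bromide F4.
   - Aqueous trifluoroacetic acid removes the acetonide, and the freed C8 hydroxyl, cis to the ester, closes to the bromomethyl butenolide F5.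
   - Zinc-mediated Barbier allylation of 11 (Zn dust, THF/saturated aqueous NH4Cl) should attack C7 anti to the C9 arm of the ring and anti through the chair, giving the 8,12-olide diol F6.
   - Camphorsulfonic acid with 2,2-dimethoxypropane should then move the lactone from O8 to O6, because only the 6,12-olide can tie O8 and O9 into the dioxolane; this rejoins the route at 19.

3. Step 8. The ester may be over-reduced, the propargylic oxygen may be lost from the aluminium intermediate (allene formation), or the vinylalane may alkylate sluggishly. Fallback, from 15 back to 17: Pd(PPh3)4-catalysed syn-hydrostannation with Bu3SnH gives the α-stannyl enoate F7. Iododestannylation (I2, CH2Cl2, 0 °C) gives the α-iodo enoate F8 with the same geometry. Negishi coupling with (pinacolboryl)methylzinc iodide under Pd(PPh3)4 then delivers 17.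

**Further compounds**

F1 | step 13 | (6R,7S,8R,9S)-9-hydroxy-8-(triethylsilyloxy)germacra-1(10)Z,4E,11(13)-trien-12,6-olide | C=C1C(=O)O[C@@H]2/C=C(\C)CC/C=C(/C)[C@H](O)[C@H](O[Si](CC)(CC)CC)[C@@H]12
F2 | step 13 | (6R,7S,8R)-9-oxo-8-(triethylsilyloxy)germacra-1(10)Z,4E,11(13)-trien-12,6-olide | C=C1C(=O)O[C@@H]2/C=C(\C)CC/C=C(/C)C(=O)[C@H](O[Si](CC)(CC)CC)[C@@H]12
F3 | step 9 | methyl (2Z)-3-[(4R)-2,2-dimethyl-1,3-dioxolan-4-yl]-2-(hydroxymethyl)prop-2-enoate | COC(=O)/C(CO)=C\[C@@H]1COC(C)(C)O1
F4 | step 9 | methyl (2E)-2-(bromomethyl)-3-[(4R)-2,2-dimethyl-1,3-dioxolan-4-yl]prop-2-enoate | COC(=O)/C(CBr)=C\[C@@H]1COC(C)(C)O1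
F5 | step 9 | (5R)-3-(bromomethyl)-5-(hydroxymethyl)furan-2(5H)-one | BrCC1=C[C@H](CO)OC1=O
F6 | step 9 | (4S,5R)-4-[(1R,2E,6Z)-1-hydroxy-7-iodo-3-methylocta-2,6-dien-1-yl]-5-(hydroxymethyl)-3-methylideneoxolan-2-one | C=C1C(=O)O[C@@H](CO)[C@@H]1[C@H](O)/C=C(\C)CC/C=C(/C)I
F7 | step 8 | methyl (2E)-3-[(4R)-2,2-dimethyl-1,3-dioxolan-4-yl]-2-(tributylstannyl)prop-2-enoate | COC(=O)/C([Sn](CCCC)(CCCC)CCCC)=C\[C@@H]1COC(C)(C)O1
F8 | step 8 | methyl (2E)-3-[(4R)-2,2-dimethyl-1,3-dioxolan-4-yl]-2-iodoprop-2-enoate | COC(=O)/C(I)=C\[C@@H]1COC(C)(C)O1
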